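**Retrosynthetic overview**
1. Target ⇐ MOM removal, Wittig C2 extension and nitrile→aldehyde from nitrile 11; the C7 carbon is carried as C≡N and both aryl units come from 5-hydroxyvanillin.
2. Key disconnection: the 1,4-dioxane ring (O1–C2–C3–O4–C4a–C8a) of 11 ⇐ the seven-membered ring (O1–C2–C3–C4–O5–C5a–C9a) of 1,5-benzodioxepin-3-one 9, by DKR reduction to the cis-3-ol and Smiles transfer of C5a from O5 to the C3 oxygen; C4–O5 leaves the ring as the CH2OH group.
3. Enabling feature: in the target, C4a (bearing O4) is para to C7, the carbon of the propenal chain, while C8a (bearing O1) is meta; with C7 as a nitrile only that carbon accepts an alkoxide, so the aryl–O bond moves from the primary to the secondary oxygen and nowhere else.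
4. Stereochemistry: racemic, enolisable 9 → cis-(2R,3R) alcohol (catalyst control plus dynamic resolution) → trans-(2R,3R) benzodioxane with retention at both carbons.
5. Ring order: both arenes are bought; the seven-membered ring is made by 4-O-allylation of the catechol and 7-endo epoxide opening by the 3-OH; it is contracted to the six-membered ring in step 8.

Key step: step 8

Abbreviation: Ar = 3-methoxy-4,5-bis(methoxymethoxy)phenyl.
Assumption: the sense of induction of the Ru catalyst on ketone 9 is taken from the 2-substituted cycloalkanone model; if it does not transfer, the mirror-image catalyst is used.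

Step 1
Reactants: 1 3,4-dihydroxy-5-methoxybenzaldehyde (5-hydroxyvanillin)
Product: 2 3,4-dihydroxy-5-methoxybenzonitrile
Conditions: NH2OH·HCl, HCO2Na, HCO2H, reflux
Reagents that add atoms: hydroxylamine hydrochloride, Cl.NO
Why: One-pot oxime formation and formic-acid dehydration (aldehyde-to-nitrile conversion) parks the future C7 carbon at a level that survives base, hydride and hydrogenation and activates the para carbon for SNAr.

Step 2
Reactants: 1 3,4-dihydroxy-5-methoxybenzaldehyde
Product: 3 3-methoxy-4,5-bis(methoxymethoxy)benzaldehyde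
Conditions: MOMCl, i-Pr2NEt, CH2Cl2, 0 °C→rt
Reagents that add atoms: chloromethyl methyl ether, COCCl
Why: Standard MOM protection of both phenols (Williamson-type acetalisation); the MOM ethers should survive Grignard addition, base, oxidation and hydrogenation and leave under dilute acid at the end.

Step 3
Reactants: 3 3-methoxy-4,5-bis(methoxymethoxy)benzaldehyde
Product: 4 1-Ar-prop-2-en-1-ol (racemic)
Conditions: CH2=CHMgBr, THF, −78→0 °C; then H2O
Reagents that add atoms: vinylmagnesium bromide, C=C[Mg]Br
Why: Grignard 1,2-addition to an aromatic aldehyde; the racemic carbinol centre is destroyed in the next step.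

Step 4
Reactants: 4 1-Ar-prop-2-en-1-ol
Product: 5 5-[(1E)-3-chloroprop-1-en-1-yl]-1-methoxy-2,3-bis(methoxymethoxy)benzene
Conditions: SOCl2, pyridine, Et2O, −10 °C→rt
Reagents that add atoms: thionyl chloride, ClS(Cl)=O
Why: Chlorodehydroxylation with allylic transposition (SNi′/ion-pair collapse of the chlorosulfite of a 1-arylallyl alcohol) should give the conjugated, thermodynamically preferred (E)-cinnamyl chloride.

Step 5
Reactants: 2 3,4-dihydroxy-5-methoxybenzonitrile; 5 the (E)-cinnamyl chloride
Product: 6 3-hydroxy-5-methoxy-4-{[(2E)-3-Ar-prop-2-en-1-yl]oxy}benzonitrile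
Conditions: NaHCO3 (1.1 equiv), NaI (cat.), DMF, 40 °C
Reagents that add atoms: none
Why: Williamson etherification under monoanion control: the weak base ionises only the more acidic 4-OH (para to C≡N), so the allyl unit goes on the oxygen that is exchanged later.

Step 6
Reactants: 6 3-hydroxy-5-methoxy-4-{[(2E)-3-Ar-prop-2-en-1-yl]oxy}benzonitrile
Product: 8 3-hydroxy-6-methoxy-2-Ar-3,4-dihydro-2H-1,5-benzodioxepine-8-carbonitrile (racemic; trans/cis mixture), via rac-trans-epoxide 7 (not isolated)
Conditions: DMDO, acetone, −20→0 °C; evaporate; CSA (5 mol %), CH2Cl2, −20 °C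
Reagents that add atoms: dimethyldioxirane, CC1(C)OO1
Why: Neutral epoxidation of the electron-rich styrene, then acid-catalysed 7-endo opening of the epoxide at the p-alkoxybenzylic carbon by the neighbouring phenol (epoxide–phenol cycloetherification); the configuration of 8 does not matter because both centres are erased or re-set later.

Step 7
Reactants: 8 the benzodioxepin-3-ol
Product: 9 6-methoxy-2-Ar-3-oxo-3,4-dihydro-2H-1,5-benzodioxepine-8-carbonitrile (racemic; C2 labile)
Conditions: Dess–Martin periodinane, CH2Cl2, 0 °C→rt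
Reagents that add atoms: none
Why: Dess–Martin oxidation of a secondary alcohol erases C3 and makes C2 (α-aryl, α-aryloxy) configurationally labile for the dynamic step.

Step 8
Reactants: 9 the racemic benzodioxepin-3-one
Product: 11 (2R,3R)-3-(hydroxymethyl)-5-methoxy-2-Ar-2,3-dihydro-1,4-benzodioxine-7-carbonitrile, via cis-(2R,3R)-benzodioxepin-3-ol 10 (not isolated)
Conditions: trans-RuCl2[(S)-xylbinap][(R,R)-dpen] (1 mol %), KOt-Bu (10 mol %), H2 (10 atm), i-PrOH/THF, 25 °C; then vent, evaporate, KOt-Bu (to 30 mol %), DMSO, 25→40 °C; aq. NH4Cl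
Reagents that add atoms: none
Why: Proposed new method: under Noyori-type Ru(diphosphine)(diamine)/alkoxide hydrogenation the enolisable ketone 9 should racemise faster than it is reduced, so it is funnelled by dynamic kinetic resolution into the cis alkoxide of 10, which in DMSO adds through O3 to C5a (ipso, para to C≡N) and, via a cyano-stabilised spiro σ-adduct, expels O5 with C4 (Smiles rearrangement). The closest known reaction types are the DKR hydrogenation of 2-aryl- and 2-aryloxycycloalkanones to cis alcohols and the O→O Smiles aryl migration of 2-(nitroaryloxy)ethoxides; new are their coupling and the use of a nitrile-only activated, trioxygenated ring in a ring contraction. The one ring closed is the 1,4-dioxane ring, by transannular ipso attack across the seven-membered ring (5-exo-trig with respect to the transient spiro-1,3-dioxolane) followed by C5a–O5 scission, which turns the 1,5-benzodioxepine into the 1,4-benzodioxane and releases C4 as CH2OH. C3 is set by the chiral Ru–H/N–H catalyst (catalyst control) and C2 by the dynamic resolution, hydride being delivered to the face anti to the C2 aryl group of the matched enantiomer; the Smiles step breaks no bond at C2 or C3, so cis-(2R,3R) in the seven-membered ring is transcribed as trans-(2R,3R) in the six-membered ring. The step needs attack at C5a and not C9a, which the para (versus meta) position of the nitrile secures, and aryl transfer and not epoxide formation at C4, which the poor aryloxide leaving group at sp3 carbon and the five-membered spiro transition state secure. The contraction is driven by the seven-to-six ring change and the secondary-to-primary alkoxide change, so catalytic base should be enough.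

Step 9
Reactants: 11 the benzodioxane nitrile
Product: 12 (2R,3R)-3-(hydroxymethyl)-5-methoxy-2-Ar-2,3-dihydro-1,4-benzodioxine-7-carbaldehyde
Conditions: DIBAL-H (3 equiv), CH2Cl2, −78→−20 °C; aq. Rochelle salt, then 5% aq. citric acid, 0 °C
Reagents that add atoms: water, O
Why: DIBAL-H adds once to the aryl nitrile and the N-aluminio aldimine is hydrolysed to the aldehyde on work-up (partial nitrile reduction); the free alcohol only consumes one hydride and no stereocentre is touched.

Step 10
Reactants: 12 the benzodioxane aldehyde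
Product: 13 (2E)-3-[(2R,3R)-3-(hydroxymethyl)-5-methoxy-2-Ar-2,3-dihydro-1,4-benzodioxin-7-yl]prop-2-enal
Conditions: Ph3P=CHCHO (1.2 equiv), toluene, 80 °C
Reagents that add atoms: (triphenylphosphoranylidene)acetaldehyde, O=CC=P(c1ccccc1)(c1ccccc1)c1ccccc1
Why: Wittig olefination with the stabilised formylmethylene ylide should give the (E)-enal; a near-stoichiometric amount of ylide limits double homologation.

Step 11
Reactants: 13 the bis-MOM enal
Product: 14 (2E)-3-[(2R,3R)-2-(3,4-dihydroxy-5-methoxyphenyl)-3-(hydroxymethyl)-5-methoxy-2,3-dihydro-1,4-benzodioxin-7-yl]prop-2-enal (target)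
Conditions: 2 M aq. HCl, THF, 40 °C, under Ar
Reagents that add atoms: none
Why: Acid hydrolysis of the two phenolic MOM acetals; the enal and the primary alcohol tolerate dilute acid, and any reversible opening of the p-hydroxybenzylic C2–O1 bond returns mainly the thermodynamically preferred trans isomer.

**Compound list**
1 | 3,4-dihydroxy-5-methoxybenzaldehyde (5-hydroxyvanillin) | COc1cc(C=O)cc(O)c1O | starting material
2 | 3,4-dihydroxy-5-methoxybenzonitrile | COc1cc(C#N)cc(O)c1O | intermediate
3 | 3-methoxy-4,5-bis(methoxymethoxy)benzaldehyde | COCOc1cc(C=O)cc(OC)c1OCOC | intermediate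
4 | 1-[3-methoxy-4,5-bis(methoxymethoxy)phenyl]prop-2-en-1-ol (racemic) | C=CC(O)c1cc(OC)c(OCOC)c(OCOC)c1 | intermediate
5 | 5-[(1E)-3-chloroprop-1-en-1-yl]-1-methoxy-2,3-bis(methoxymethoxy)benzene | ClC/C=C/c1cc(OC)c(OCOC)c(OCOC)c1 | intermediate
6 | 3-hydroxy-5-methoxy-4-{[(2E)-3-[3-methoxy-4,5-bis(methoxymethoxy)phenyl]prop-2-en-1-yl]oxy}benzonitrile | N#Cc1cc(O)c(OC/C=C/c2cc(OC)c(OCOC)c(OCOC)c2)c(OC)c1 | intermediate
7 | 3-hydroxy-5-methoxy-4-{[(2R*,3R*)-3-[3-methoxy-4,5-bis(methoxymethoxy)phenyl]oxiran-2-yl]methoxy}benzonitrile (racemic trans-epoxide, one enantiomer drawn) | N#Cc1cc(O)c(OC[C@H]2O[C@@H]2c3cc(OC)c(OCOC)c(OCOC)c3)c(OC)c1 | intermediate (not isolated)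
8 | 3-hydroxy-6-methoxy-2-[3-methoxy-4,5-bis(methoxymethoxy)phenyl]-3,4-dihydro-2H-1,5-benzodioxepine-8-carbonitrile (racemic, trans/cis mixture) | N#Cc1cc2OC(c3cc(OC)c(OCOC)c(OCOC)c3)C(O)COc2c(OC)c1 | intermediate
9 | 6-methoxy-2-[3-methoxy-4,5-bis(methoxymethoxy)phenyl]-3-oxo-3,4-dihydro-2H-1,5-benzodioxepine-8-carbonitrile (racemic) | N#Cc1cc2OC(c3cc(OC)c(OCOC)c(OCOC)c3)C(=O)COc2c(OC)c1 | intermediate
10 | (2R,3R)-3-hydroxy-6-methoxy-2-[3-methoxy-4,5-bis(methoxymethoxy)phenyl]-3,4-dihydro-2H-1,5-benzodioxepine-8-carbonitrile (cis) | COc1cc([C@H]2Oc3cc(C#N)cc(OC)c3OC[C@H]2O)cc(OCOC)c1OCOC | intermediate (not isolated)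
11 | (2R,3R)-3-(hydroxymethyl)-5-methoxy-2-[3-methoxy-4,5-bis(methoxymethoxy)phenyl]-2,3-dihydro-1,4-benzodioxine-7-carbonitrile (trans) | COc1cc([C@H]2Oc3cc(C#N)cc(OC)c3O[C@@H]2CO)cc(OCOC)c1OCOC | intermediate
12 | (2R,3R)-3-(hydroxymethyl)-5-methoxy-2-[3-methoxy-4,5-bis(methoxymethoxy)phenyl]-2,3-dihydro-1,4-benzodioxine-7-carbaldehyde | COc1cc([C@H]2Oc3cc(C=O)cc(OC)c3O[C@@H]2CO)cc(OCOC)c1OCOC | intermediate
13 | (2E)-3-[(2R,3R)-3-(hydroxymethyl)-5-methoxy-2-[3-methoxy-4,5-bis(methoxymethoxy)phenyl]-2,3-dihydro-1,4-benzodioxin-7-yl]prop-2-enal | COc1cc([C@H]2Oc3cc(/C=C/C=O)cc(OC)c3O[C@@H]2CO)cc(OCOC)c1OCOC | intermediate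
14 | (2E)-3-[(2R,3R)-2-(3,4-dihydroxy-5-methoxyphenyl)-3-(hydroxymethyl)-5-methoxy-2,3-dihydro-1,4-benzodioxin-7-yl]prop-2-enal | COc1cc([C@H]2Oc3cc(/C=C/C=O)cc(OC)c3O[C@@H]2CO)cc(O)c1O | target

**Step count:** 11 steps in total; longest linear sequence 10 steps (1 → 3 → 4 → 5 → 6 → 8 → 9 → 11 → 12 → 13 → 14).

**Steps most likely to fail**

Step 8 (proposed new method). The dynamic resolution may discriminate poorly, because the ketone has no aryl group on the carbonyl carbon, which would lower the cis selectivity or the enantiomeric purity. The alkoxide may also add too slowly to a ring that is activated only by one nitrile, or displacement at C4 (epoxide formation, inversion at C3) may compete with aryl transfer. The fallback uses known chemistry, sets out from 3 and 2, and comes back at 11. Lewis-acid catalysed homologation of 3 with ethyl diazoacetate (NbCl5 cat.) would give ethyl 3-[3-methoxy-4,5-bis(methoxymethoxy)phenyl]-3-oxopropanoate F1. Bromination with NBS would give ethyl 2-bromo-3-[3-methoxy-4,5-bis(methoxymethoxy)phenyl]-3-oxopropanoate F2. O-alkylation of 2 at its acidic 4-OH (K2CO3, acetone) would give ethyl 2-(4-cyano-2-hydroxy-6-methoxyphenoxy)-3-[3-methoxy-4,5-bis(methoxymethoxy)phenyl]-3-oxopropanoate F3. Transfer hydrogenation with dynamic kinetic resolution (Ru–TsDPEN, HCO2H/Et3N) would give ethyl (2S,3R)-2-(4-cyano-2-hydroxy-6-methoxyphenoxy)-3-hydroxy-3-[3-methoxy-4,5-bis(methoxymethoxy)phenyl]propanoate F4. LiBH4 would reduce the ester to 3-hydroxy-4-{[(1R,2R)-1,3-dihydroxy-1-[3-methoxy-4,5-bis(methoxymethoxy)phenyl]propan-2-yl]oxy}-5-methoxybenzonitrile F5. Acid-catalysed benzylic cycloetherification (CSA cat., CH2Cl2) under thermodynamic control would then close the trans-benzodioxane 11 directly.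

Step 6. After ionisation of the epoxide, a 1,2-hydride shift (Meinwald pathway) or intermolecular capture of the benzylic cation may outrun the entropically slower seven-membered closure, and the acid may start to remove MOM groups. The fallback sets out from 6 and comes back at 8. Iodoetherification (NIS, CH2Cl2), in which the phenol opens the iodonium ion at the benzylic carbon, would give rac-(2R*,3S*)-3-iodo-6-methoxy-2-[3-methoxy-4,5-bis(methoxymethoxy)phenyl]-3,4-dihydro-2H-1,5-benzodioxepine-8-carbonitrile F6. Elimination with DBU towards C4 would give 6-methoxy-2-[3-methoxy-4,5-bis(methoxymethoxy)phenyl]-2H-1,5-benzodioxepine-8-carbonitrile F7. Hydroboration–oxidation of this enol ether (9-BBN, then NaBO3) would place the hydroxyl at C3 and return 8.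

Step 5. Alkylation may occur on the wrong oxygen or twice, and the labile allylic chloride may be lost by solvolysis before it is used. The fallback sets out from 4 (with 2) and comes back at 6, bypassing chloride 5. Acylation of 4 (ClCO2Me, pyridine) would give methyl 1-[3-methoxy-4,5-bis(methoxymethoxy)phenyl]prop-2-en-1-yl carbonate F8. Tsuji–Trost O-allylation of 2 (Pd(PPh3)4, THF, rt, short reaction time) should deliver the linear (E)-ether 6, the more acidic 4-OH being ionised by the methoxide that the carbonate releases.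

Further compounds
F1 | step 8 | ethyl 3-[3-methoxy-4,5-bis(methoxymethoxy)phenyl]-3-oxopropanoate | CCOC(=O)CC(=O)c1cc(OC)c(OCOC)c(OCOC)c1
F2 | step 8 | ethyl 2-bromo-3-[3-methoxy-4,5-bis(methoxymethoxy)phenyl]-3-oxopropanoate (racemic) | CCOC(=O)C(Br)C(=O)c1cc(OC)c(OCOC)c(OCOC)c1
F3 | step 8 | ethyl 2-(4-cyano-2-hydroxy-6-methoxyphenoxy)-3-[3-methoxy-4,5-bis(methoxymethoxy)phenyl]-3-oxopropanoate (racemic) | CCOC(=O)C(Oc1c(O)cc(C#N)cc1OC)C(=O)c1cc(OC)c(OCOC)c(OCOC)c1
F4 | step 8 | ethyl (2S,3R)-2-(4-cyano-2-hydroxy-6-methoxyphenoxy)-3-hydroxy-3-[3-methoxy-4,5-bis(methoxymethoxy)phenyl]propanoate | CCOC(=O)[C@@H](Oc1c(O)cc(C#N)cc1OC)[C@H](O)c1cc(OC)c(OCOC)c(OCOC)c1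
F5 | step 8 | 3-hydroxy-4-{[(1R,2R)-1,3-dihydroxy-1-[3-methoxy-4,5-bis(methoxymethoxy)phenyl]propan-2-yl]oxy}-5-methoxybenzonitrile | OC[C@@H](Oc1c(O)cc(C#N)cc1OC)[C@H](O)c1cc(OC)c(OCOC)c(OCOC)c1
F6 | step 6 | rac-(2R*,3S*)-3-iodo-6-methoxy-2-[3-methoxy-4,5-bis(methoxymethoxy)phenyl]-3,4-dihydro-2H-1,5-benzodioxepine-8-carbonitrile (trans, one enantiomer drawn) | COc1cc([C@H]2Oc3cc(C#N)cc(OC)c3OC[C@@H]2I)cc(OCOC)c1OCOC
F7 | step 6 | 6-methoxy-2-[3-methoxy-4,5-bis(methoxymethoxy)phenyl]-2H-1,5-benzodioxepine-8-carbonitrile (racemic) | COc1cc(C2Oc3cc(C#N)cc(OC)c3OC=C2)cc(OCOC)c1OCOC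
F8 | step 5 | methyl 1-[3-methoxy-4,5-bis(methoxymethoxy)phenyl]prop-2-en-1-yl carbonate (racemic) | C=CC(OC(=O)OC)c1cc(OC)c(OCOC)c(OCOC)c1
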